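Retrosynthesis: the C8 ester C–O bond is cut first (Mitsunobu esterification with inversion), then the oxirane C–O bonds (epoxidation of a 1(10)E olefin), then the lactone at O–C6 and C11–C7, which leads back to a ten-membered (4Z,6Z)-dienol and 2-bromoacrylic acid; the carbocycle is cut at C3–C4 and the chain at C4=C5, C5–C6, C1–C2, C10–C14 and C8–C9.
Structural feature used: the lactone oxygen sits on C6, which is allylic to the C4=C5 bond, and C11 sits on the neighbouring C7, so the γ-lactone plus the 4,5-olefin is the pattern left by 1,2-carbo-oxygenation of a C4=C5–C6=C7 diene held Z,Z inside the ten-membered ring.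
Forward: a linear C3–C10 chain is assembled (propargylation, carboalumination/ethylene oxide, formylation, iodo-olefination), the ten-membered carbocycle is closed first (NiCl2/CrCl2), its ring alkyne is reduced to the Z olefin, the γ-lactone is then annulated in one palladium-catalysed step, and the oxirane and the furoate follow.
Stereochemistry: C8 comes from a catalytic asymmetric propargylation (set S, inverted to R in the esterification), C3 from ligand-controlled alkenylchromium addition, C6 and C7 from C8 by substrate control in the annulation (carbon and oxygen delivered to one face), and C1/C10 from a Shi epoxidation. The 1(10)E olefin comes from syn methylalumination, 4Z from a Z-iodoalkene and 6Z from cis-hydrogenation of the ring alkyne.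

Key step: step 11

Remark: ring atoms keep the germacrane numbering of the target in every compound (ring C1–C10, lactone carbons C11–C13, C14 on C10, C15 on C4); compounds 1, 2, 16 and 19 are taken as commercial.

Step 1
Reactants: 1 3-(trimethylsilyl)prop-2-ynal; 2 allenylboronic acid pinacol ester
Product: 3 (S)-1-(trimethylsilyl)hexa-1,5-diyn-3-ol
Conditions: (S)-3,3'-bis(2,4,6-triisopropylphenyl)-1,1'-binaphthyl-2,2'-diyl hydrogen phosphate (5 mol%), 4 Å MS, toluene, −20 °C; aq. work-up
Reagents that add atoms: none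
Why: Chiral-phosphoric-acid-catalysed propargylation of an aldehyde with an allenylboronate (SE2' transfer through a six-membered transition state in which the acid holds boronate and aldehyde) should give the homopropargylic alcohol, the (S)-catalyst being chosen to direct attack to the Si face of the ynal so that C8 is formed as S.

Step 2
Reactants: 3 (S)-1-(trimethylsilyl)hexa-1,5-diyn-3-ol
Product: 4 (S)-3-(triethylsilyloxy)-1-(trimethylsilyl)hexa-1,5-diyne
Conditions: Et3SiCl, imidazole, DMF, 0 °C
Reagents that add atoms: chlorotriethylsilane CC[Si](Cl)(CC)CC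
Why: Standard silylation of a secondary alcohol, the triethylsilyl ether being chosen because it can later be removed in the presence of a tert-butyldimethylsilyl ether.

Step 3
Reactants: 4 (S)-3-(triethylsilyloxy)-1-(trimethylsilyl)hexa-1,5-diyne
Product: 7 (3E,6S)-4-methyl-6-(triethylsilyloxy)-8-(trimethylsilyl)oct-3-en-7-yn-1-ol, via alkenylalane 5 (not isolated), via lithium alanate 6 (not isolated)
Conditions: AlMe3 (3 equiv), Cp2ZrCl2 (0.3 equiv), CH2Cl2, 0 °C → rt; volatiles removed; n-BuLi, THF, −78 °C; ethylene oxide, −78 → 0 °C; aq. KNaC4H4O6 work-up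
Reagents that add atoms: trimethylaluminium C[Al](C)C; ethylene oxide C1CO1
Why: Negishi carboalumination adds methyl and aluminium syn across the terminal alkyne only (methyl to the internal carbon, the silylated internal alkyne being inert), which fixes the 1(10)E geometry, and the lithium alanate opens ethylene oxide with retention at the alkenyl carbon to add C2 and C3.

Step 4
Reactants: 7 (3E,6S)-4-methyl-6-(triethylsilyloxy)-8-(trimethylsilyl)oct-3-en-7-yn-1-ol
Product: 9 (4S,6E)-9-hydroxy-6-methyl-4-(triethylsilyloxy)non-6-en-2-ynal, via dilithium acetylide–alkoxide 8 (not isolated)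
Conditions: MeLi·LiBr (2.5 equiv), THF, 0 °C → rt; DMF, −78 → 0 °C; inverse quench into aq. KH2PO4
Reagents that add atoms: N,N-dimethylformamide CN(C)C=O
Why: Methyllithium deprotonates the alcohol and then attacks the alkynyl silicon to free the lithium acetylide (desilylative metalation), which is formylated by DMF, the inverse quench into phosphate buffer preventing addition of dimethylamine to the ynal.

Step 5
Reactants: 9 (4S,6E)-9-hydroxy-6-methyl-4-(triethylsilyloxy)non-6-en-2-ynal
Product: 10 (3E,6S,9Z)-10-iodo-4-methyl-6-(triethylsilyloxy)undeca-3,9-dien-7-yn-1-ol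
Conditions: EtPPh3I, n-BuLi, THF, rt; I2, −78 °C; NaN(SiMe3)2, −20 °C; then 9, −78 → −20 °C (excess ylide carries the alcohol as its alkoxide)
Reagents that add atoms: ethyltriphenylphosphonium iodide CC[P+](c1ccccc1)(c1ccccc1)c1ccccc1.[I-]; iodine II
Why: Wittig olefination with the α-iodo ylide (Stork–Zhao-type iodo-olefination) is kinetically Z-selective at low temperature, so iodine ends cis to the alkynyl chain, which is the geometry that becomes the 4Z ring olefin.

Step 6
Reactants: 10 (3E,6S,9Z)-10-iodo-4-methyl-6-(triethylsilyloxy)undeca-3,9-dien-7-yn-1-ol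
Product: 11 (3E,6S,9Z)-10-iodo-4-methyl-6-(triethylsilyloxy)undeca-3,9-dien-7-ynal
Conditions: Dess–Martin periodinane, NaHCO3, CH2Cl2, 0 °C; crude aldehyde used at once
Reagents that add atoms: none
Why: Dess–Martin oxidation under buffered, non-basic conditions should give the β,γ-unsaturated aldehyde without migration of the C1=C10 bond into conjugation.

Step 7
Reactants: 11 (3E,6S,9Z)-10-iodo-4-methyl-6-(triethylsilyloxy)undeca-3,9-dien-7-ynal
Product: 12 (1S,2Z,6S,8E)-2,8-dimethyl-6-(triethylsilyloxy)cyclodeca-2,8-dien-4-yn-1-ol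
Conditions: CrCl2 (8 equiv), N-[2-(4-isopropyl-4,5-dihydrooxazol-2-yl)phenyl]methanesulfonamide (single antipode, 9 equiv), Et3N (9 equiv), NiCl2 (0.5 equiv), THF, slow addition to 0.002 M, rt
Reagents that add atoms: none
Why: Nozaki–Hiyama–Kishi macrocyclisation, in which zerovalent nickel inserts into the alkenyl C–I bond and the alkenyl group passes to trivalent chromium and adds to the aldehyde with retention of olefin geometry (C3 ends cis to C6), is a known way to close strained medium rings at high dilution, and the chiral sulfonamide ligand on chromium (antipode chosen for alkenyl delivery to the Re face of the aldehyde) is meant to set C3 as S.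

Step 8
Reactants: 12 (1S,2Z,6S,8E)-2,8-dimethyl-6-(triethylsilyloxy)cyclodeca-2,8-dien-4-yn-1-ol
Product: 13 (1S,2Z,6S,8E)-1-(tert-butyldimethylsilyloxy)-2,8-dimethyl-6-(triethylsilyloxy)cyclodeca-2,8-dien-4-yne
Conditions: TBSOTf, 2,6-lutidine, CH2Cl2, −78 °C
Reagents that add atoms: tert-butyldimethylsilyl trifluoromethanesulfonate CC(C)(C)[Si](C)(C)OS(=O)(=O)C(F)(F)F
Why: Silylation of the hindered allylic C3 alcohol with the silyl triflate protects O3 until the last step.

Step 9
Reactants: 13 (1S,2Z,6S,8E)-1-(tert-butyldimethylsilyloxy)-2,8-dimethyl-6-(triethylsilyloxy)cyclodeca-2,8-dien-4-yne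
Product: 14 (1S,4Z,6S,8E)-6-(tert-butyldimethylsilyloxy)-5,9-dimethylcyclodeca-4,8-dien-2-yn-1-ol
Conditions: pyridinium p-toluenesulfonate (10 mol%), MeOH/CH2Cl2, 0 °C
Reagents that add atoms: none
Why: Acid-catalysed methanolysis removes the more labile triethylsilyl ether selectively in the presence of the secondary tert-butyldimethylsilyl ether and frees the C8 hydroxyl.

Step 10
Reactants: 14 (1S,4Z,6S,8E)-6-(tert-butyldimethylsilyloxy)-5,9-dimethylcyclodeca-4,8-dien-2-yn-1-ol
Product: 15 (1S,2Z,4Z,6S,8E)-6-(tert-butyldimethylsilyloxy)-5,9-dimethylcyclodeca-2,4,8-trien-1-ol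
Conditions: H2 (1 atm, 1 equiv), Pd/CaCO3 poisoned with Pb(OAc)2, quinoline, EtOAc, rt
Reagents that add atoms: none
Why: Lindlar semihydrogenation adds H2 syn to the conjugated ring alkyne and gives the 6Z olefin, the trisubstituted olefins being inert and quinoline limiting over-reduction.

Step 11
Reactants: 15 (1S,2Z,4Z,6S,8E)-6-(tert-butyldimethylsilyloxy)-5,9-dimethylcyclodeca-2,4,8-trien-1-ol; 16 2-bromoacrylic acid
Product: 17 (3aR,4S,6E,9S,10Z,11aS)-9-(tert-butyldimethylsilyloxy)-4-hydroxy-6,10-dimethyl-3-methylidene-3a,4,5,8,9,11a-hexahydrocyclodeca[b]furan-2(3H)-one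
Conditions: Pd(OAc)2 (10 mol%), PPh3 (20 mol%), Na2CO3 (2.5 equiv), n-Bu4NCl (1 equiv), DMF, 60 °C; 16 added slowly
Reagents that add atoms: none
Why: Zerovalent palladium inserts into the C–Br bond of the 2-bromoacrylate, the alkenylpalladium adds syn across C6=C7 of the diene with C11 going to the less substituted terminus C7, and the π-allylpalladium that then spans C4–C5–C6 is closed at C6 by the metal-bound carboxylate, which returns zerovalent palladium. The closest known reaction type is the Larock heteroannulation of 1,3-dienes with vinylic or aryl halides that carry a carboxylic acid, phenol or amine. The γ-lactone closes in a 5-exo sense by C–O bond formation at the proximal allyl terminus (the seven-membered alternative at the fully substituted C4 is disfavoured), so the C4=C5 bond stays where the target has it and, held by the ten-membered ring, should keep its Z geometry. C6 and C7 are set cis to each other because carbon and oxygen are both delivered from the palladium-bearing face (syn carbopalladation, then inner-sphere C–O formation). Their sense relative to C8 should follow from attack on the outer face of the Z olefin in the conformer in which H8 eclipses C6=C7 (A1,3 strain), the face on which the free C8 hydroxyl lies and can guide the metal, which translates 8S into 7R and 6S. The step needs regioselectivity for C7 over C4 and chemoselectivity for the diene over the C1=C10 olefin; the first rests on the substitution pattern of the diene termini and the allyl stabilisation, the second on the inertness of isolated trisubstituted olefins to carbopalladation.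

Step 12
Reactants: 17 (3aR,4S,6E,9S,10Z,11aS)-9-(tert-butyldimethylsilyloxy)-4-hydroxy-6,10-dimethyl-3-methylidene-3a,4,5,8,9,11a-hexahydrocyclodeca[b]furan-2(3H)-one
Product: 18 (1R,3S,6S,7R,8S,10R)-1,10-epoxy-8-hydroxy-3-(tert-butyldimethylsilyloxy)germacra-4Z,11(13)-dien-12,6-olide
Conditions: 1,2:4,5-di-O-isopropylidene-β-D-erythro-2,3-hexodiulo-2,6-pyranose (30 mol%), KHSO5 (as 2KHSO5·KHSO4·K2SO4), K2CO3, n-Bu4NHSO4, MeCN/dimethoxymethane/aq. Na2B4O7 buffer, 0 °C
Reagents that add atoms: potassium peroxymonosulfate [K+].[O-]S(=O)(=O)OO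
Why: Shi epoxidation, in which the chiral dioxirane formed in situ from the fructose-derived ketone attacks the electron-rich E-trisubstituted C1=C10 olefin through a spiro transition state, should give the (1R,10R)-epoxide under reagent control, while the C4=C5 olefin (deactivated by two allylic oxygens) and the electron-poor methylene lactone should be spared.

Step 13
Reactants: 18 (1R,3S,6S,7R,8S,10R)-1,10-epoxy-8-hydroxy-3-(tert-butyldimethylsilyloxy)germacra-4Z,11(13)-dien-12,6-olide; 19 furan-3-carboxylic acid
Product: 20 (1R,3S,6S,7R,8R,10R)-1,10-epoxy-8-(furan-3-carbonyloxy)-3-(tert-butyldimethylsilyloxy)germacra-4Z,11(13)-dien-12,6-olide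
Conditions: PPh3, DIAD, toluene, 0 °C → rt (betaine formed before the substrate is added)
Reagents that add atoms: none
Why: Mitsunobu esterification activates the C8 alcohol as an alkoxyphosphonium ion that is displaced by 3-furoate in an SN2 reaction, which installs the ester and inverts C8 from S to R in one operation.

Step 14
Reactants: 20 (1R,3S,6S,7R,8R,10R)-1,10-epoxy-8-(furan-3-carbonyloxy)-3-(tert-butyldimethylsilyloxy)germacra-4Z,11(13)-dien-12,6-olide
Product: 21 (1R,3S,6S,7R,8R,10R)-1,10-epoxy-8-(furan-3-carbonyloxy)-3-hydroxygermacra-4Z,11(13)-dien-12,6-olide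
Conditions: n-Bu4NF, AcOH (1:1), THF, 0 °C → rt
Reagents that add atoms: none
Why: Fluoride cleaves the Si–O bond of the silyl ether, and buffering with acetic acid keeps the medium near neutral so that the epoxide, the furoate and the methylene lactone should survive.

Compound list
1 | 3-(trimethylsilyl)prop-2-ynal | C[Si](C)(C)C#CC=O | starting material
2 | allenylboronic acid pinacol ester | C=C=CB1OC(C)(C)C(C)(C)O1 | starting material
3 | (S)-1-(trimethylsilyl)hexa-1,5-diyn-3-ol | C[Si](C)(C)C#C[C@@H](O)CC#C | intermediate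
4 | (S)-3-(triethylsilyloxy)-1-(trimethylsilyl)hexa-1,5-diyne | C[Si](C)(C)C#C[C@@H](O[Si](CC)(CC)CC)CC#C | intermediate
5 | dimethyl[(1E,4S)-2-methyl-4-(triethylsilyloxy)-6-(trimethylsilyl)hex-1-en-5-yn-1-yl]alane | C[Si](C)(C)C#C[C@@H](O[Si](CC)(CC)CC)C/C(C)=C/[Al](C)C | intermediate
6 | lithium butyldimethyl[(1E,4S)-2-methyl-4-(triethylsilyloxy)-6-(trimethylsilyl)hex-1-en-5-yn-1-yl]aluminate | [Li+].C[Si](C)(C)C#C[C@@H](O[Si](CC)(CC)CC)C/C(C)=C/[Al-](C)(C)CCCC | intermediate
7 | (3E,6S)-4-methyl-6-(triethylsilyloxy)-8-(trimethylsilyl)oct-3-en-7-yn-1-ol | C[Si](C)(C)C#C[C@@H](O[Si](CC)(CC)CC)C/C(C)=C/CCO | intermediate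
8 | dilithium salt of (3E,6S)-4-methyl-6-(triethylsilyloxy)oct-3-en-7-yn-1-ol (C8 acetylide/O1 alkoxide) | [Li]C#C[C@@H](O[Si](CC)(CC)CC)C/C(C)=C/CCO[Li] | intermediate
9 | (4S,6E)-9-hydroxy-6-methyl-4-(triethylsilyloxy)non-6-en-2-ynal | O=CC#C[C@@H](O[Si](CC)(CC)CC)C/C(C)=C/CCO | intermediate
10 | (3E,6S,9Z)-10-iodo-4-methyl-6-(triethylsilyloxy)undeca-3,9-dien-7-yn-1-ol | I/C(C)=C\C#C[C@@H](O[Si](CC)(CC)CC)C/C(C)=C/CCO | intermediate
11 | (3E,6S,9Z)-10-iodo-4-methyl-6-(triethylsilyloxy)undeca-3,9-dien-7-ynal | I/C(C)=C\C#C[C@@H](O[Si](CC)(CC)CC)C/C(C)=C/CC=O | intermediate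
12 | (1S,2Z,6S,8E)-2,8-dimethyl-6-(triethylsilyloxy)cyclodeca-2,8-dien-4-yn-1-ol | [C@@H]1(O[Si](CC)(CC)CC)C#C/C=C(/C)[C@@H](O)C/C=C(\C)C1 | intermediate
13 | (1S,2Z,6S,8E)-1-(tert-butyldimethylsilyloxy)-2,8-dimethyl-6-(triethylsilyloxy)cyclodeca-2,8-dien-4-yne | [C@@H]1(O[Si](CC)(CC)CC)C#C/C=C(/C)[C@@H](O[Si](C)(C)C(C)(C)C)C/C=C(\C)C1 | intermediate
14 | (1S,4Z,6S,8E)-6-(tert-butyldimethylsilyloxy)-5,9-dimethylcyclodeca-4,8-dien-2-yn-1-ol | [C@@H]1(O)C#C/C=C(/C)[C@@H](O[Si](C)(C)C(C)(C)C)C/C=C(\C)C1 | intermediate
15 | (1S,2Z,4Z,6S,8E)-6-(tert-butyldimethylsilyloxy)-5,9-dimethylcyclodeca-2,4,8-trien-1-ol | [C@@H]1(O)/C=C\C=C(\C)[C@@H](O[Si](C)(C)C(C)(C)C)C/C=C(\C)C1 | intermediate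
16 | 2-bromoacrylic acid | C=C(Br)C(=O)O | starting material
17 | (3aR,4S,6E,9S,10Z,11aS)-9-(tert-butyldimethylsilyloxy)-4-hydroxy-6,10-dimethyl-3-methylidene-3a,4,5,8,9,11a-hexahydrocyclodeca[b]furan-2(3H)-one | C=C1C(=O)O[C@H]2/C=C(/C)[C@@H](O[Si](C)(C)C(C)(C)C)C/C=C(\C)C[C@H](O)[C@@H]12 | intermediate
18 | (1R,3S,6S,7R,8S,10R)-1,10-epoxy-8-hydroxy-3-(tert-butyldimethylsilyloxy)germacra-4Z,11(13)-dien-12,6-olide | C=C1C(=O)O[C@H]2/C=C(/C)[C@@H](O[Si](C)(C)C(C)(C)C)C[C@H]3O[C@]3(C)C[C@H](O)[C@@H]12 | intermediate
19 | furan-3-carboxylic acid | OC(=O)c1ccoc1 | starting material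
20 | (1R,3S,6S,7R,8R,10R)-1,10-epoxy-8-(furan-3-carbonyloxy)-3-(tert-butyldimethylsilyloxy)germacra-4Z,11(13)-dien-12,6-olide | C=C1C(=O)O[C@H]2/C=C(/C)[C@@H](O[Si](C)(C)C(C)(C)C)C[C@H]3O[C@]3(C)C[C@@H](OC(=O)c3ccoc3)[C@@H]12 | intermediate
21 | (1R,3S,6S,7R,8R,10R)-1,10-epoxy-8-(furan-3-carbonyloxy)-3-hydroxygermacra-4Z,11(13)-dien-12,6-olide (CNP0390850.1) | C=C1C(=O)O[C@H]2/C=C(/C)[C@@H](O)C[C@H]3O[C@]3(C)C[C@@H](OC(=O)c3ccoc3)[C@@H]12 | target

Total step count: 14. Longest linear sequence: 14 steps (from 1 to 21).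

Steps most likely to fail

Step 11. The carbopalladation may take place on the other face of C6=C7 than the conformational model predicts (poor or reversed facial selectivity with respect to the C8 carbinol), which would set C6 and C7 in the wrong sense relative to the rest of the ring. The fallback moves the C8 inversion ahead of the annulation and finishes with an esterification that retains configuration. It sets out from 15, which is oxidised with MnO2 in CH2Cl2 to the ten-membered dienone F1 and reduced with (S)-Me-CBS oxazaborolidine and catecholborane to the C8-epimeric dienol F2. The same palladium annulation with 16 should then give the 8R hydroxy lactone F3, and Shi epoxidation as in step 12 the epoxy alcohol F4. Acylation with commercial 3-furoyl chloride, pyridine and DMAP comes back to the route at 20.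

Step 7. Ligand control over the new C3 carbinol may be overridden by the strain of the closing ring (low or wrong diastereoselectivity), apart from competing oligomerisation. The fallback sets C3 by ketone reduction instead of during the C–C bond formation. It sets out from 11, which is closed without chiral ligand (CrCl2, cat. NiCl2, DMSO, high dilution) to the C3-epimeric enynol mixture F5. Dess–Martin oxidation gives the enynone F6, and reduction with (R)-Me-CBS oxazaborolidine and catecholborane at −78 °C comes back to the route at 12.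

Step 13. At the hindered ring carbinol, elimination or attack of the phosphine on the methylene lactone may outrun the SN2 displacement. The fallback separates activation from displacement. It sets out from 18, which is converted with ClCH2SO2Cl and pyridine into the chloromethanesulfonate F7. This is displaced with inversion by caesium furan-3-carboxylate F8 (from 19 and Cs2CO3) with 18-crown-6 in toluene at 60 °C, which comes back to the route at 20.

Further compounds
F1 | step 11 | (2Z,4Z,6S,8E)-6-(tert-butyldimethylsilyloxy)-5,9-dimethylcyclodeca-2,4,8-trien-1-one | O=C1/C=C\C=C(\C)[C@@H](O[Si](C)(C)C(C)(C)C)C/C=C(\C)C1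
F2 | step 11 | (1R,2Z,4Z,6S,8E)-6-(tert-butyldimethylsilyloxy)-5,9-dimethylcyclodeca-2,4,8-trien-1-ol | [C@H]1(O)/C=C\C=C(\C)[C@@H](O[Si](C)(C)C(C)(C)C)C/C=C(\C)C1
F3 | step 11 | (3aR,4R,6E,9S,10Z,11aS)-9-(tert-butyldimethylsilyloxy)-4-hydroxy-6,10-dimethyl-3-methylidene-3a,4,5,8,9,11a-hexahydrocyclodeca[b]furan-2(3H)-one | C=C1C(=O)O[C@H]2/C=C(/C)[C@@H](O[Si](C)(C)C(C)(C)C)C/C=C(\C)C[C@@H](O)[C@@H]12
F4 | step 11 | (1R,3S,6S,7R,8R,10R)-1,10-epoxy-8-hydroxy-3-(tert-butyldimethylsilyloxy)germacra-4Z,11(13)-dien-12,6-olide | C=C1C(=O)O[C@H]2/C=C(/C)[C@@H](O[Si](C)(C)C(C)(C)C)C[C@H]3O[C@]3(C)C[C@@H](O)[C@@H]12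
F5 | step 7 | (2Z,6S,8E)-2,8-dimethyl-6-(triethylsilyloxy)cyclodeca-2,8-dien-4-yn-1-ol as a mixture of C1 epimers | [C@@H]1(O[Si](CC)(CC)CC)C#C/C=C(/C)C(O)C/C=C(\C)C1
F6 | step 7 | (2Z,6S,8E)-2,8-dimethyl-6-(triethylsilyloxy)cyclodeca-2,8-dien-4-yn-1-one | [C@@H]1(O[Si](CC)(CC)CC)C#C/C=C(/C)C(=O)C/C=C(\C)C1
F7 | step 13 | (1R,3S,6S,7S,8S,10R)-8-(chloromethanesulfonyloxy)-1,10-epoxy-3-(tert-butyldimethylsilyloxy)germacra-4Z,11(13)-dien-12,6-olide | C=C1C(=O)O[C@H]2/C=C(/C)[C@@H](O[Si](C)(C)C(C)(C)C)C[C@H]3O[C@]3(C)C[C@H](OS(=O)(=O)CCl)[C@@H]12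
F8 | step 13 | caesium furan-3-carboxylate | [Cs+].[O-]C(=O)c1ccoc1
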